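The asked share is a ratio of two amounts, each the running sum of a rate: open intermediate that went on to target against open intermediate that fell to side product.

the same everywhere: coupling partner 0.700 equiv; free catalyst 5.2 mol%

|  | substrate | remark | time |
|---|---|---|---|
| spring | 0.10 M | a single well-mixed tank run continuously and read at steady state, 8.0 h in it on average |  |
| winter | 0.10 M | one stirred flow tank at steady state, fed with the mixture as stated, mean residence time 40.0 h |  |
| noon | 0.10 M | everything together in a closed stirred flask, run for 8.0 h | 8.0 h |
| dusk | 0.10 M (fed, over 6.40 h) | a stirred flask in which substrate is dosed at a steady rate over 6.40 h without added volume, worked up at 8.0 h | 8.0 h |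

    substrate + free catalyst ⇌ free catalyst + open intermediate (K1 = 2.7, k1 = 0.029 M⁻¹ s⁻¹)
    free catalyst + open intermediate ⇌ catalyst intermediate (K2 = 3.9 M⁻¹, k2 = 0.074 M⁻¹ s⁻¹)
    coupling partner + catalyst intermediate → free catalyst + target (k3 = 0.17 M⁻¹ s⁻¹)
    open intermediate → side product (k4 = 6.5 × 10⁻⁵ s⁻¹)

- the set-up with the highest share of target in all that became target or side product, at the outlet or at the end ("none" if the first two lie within 2 percentage points) (spring / winter / noon / dusk / none)
- share of target in all that became target or side product, at the outlet or at the end, spring
- share of target in all that became target or side product, at the outlet or at the end, winter
- share of target in all that became target or side product, at the outlet or at the end, noon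
- share of target in all that became target or side product, at the outlet or at the end, dusk

Two chemists dispute this flask. They agree on one thing: catalyst intermediate is consumed by partner at the charge with a half-life of 0.97 min, far shorter than the 0.50 h open intermediate takes to be captured, so both treat catalyst intermediate as quasi-steady.

The first chemist counts capture as final. Capture by free catalyst at the charge runs 5.92 times as fast as the fall to side product. That gives a share of 85.5%, and the vessel does not enter this figure, so the first chemist expects "none".

The second chemist objects that captured material can return. Catalyst intermediate goes back at 0.0190 s⁻¹, while partner at the charge takes it on at 0.0119 s⁻¹, slower. The capture ratio must therefore be multiplied by escape over the sum of escape and return. At the charge that gives 2.28. This is the branch ratio, a selectivity factor: the rate to target over the rate to side product at one moment, with momentary share ratio/(1+ratio), here 69.5%.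

I side with the second chemist. Partner is the smaller charge, at 0.700 equiv, and falls as target forms, and a tank runs wholly at its outlet level. Suppose a tank turns over the whole substrate with 0.5 of it becoming target. That leaves [coupling partner] at 0.0200 M, where the ratio is 0.900 and the share 47.4%. So I expect the tanks near that figure and the closed flasks higher, but my reckoning cannot order noon against dusk. The first chemist's view belongs where escape stands far above return; here, at the charge, escape is 0.626 of return.

The forecast takes the second side: best dusk, with spring 57%, winter 51%, noon 60% and dusk 62%. Its grounds are that “the share is set by how much partner is present during conversion”.

The simulation gives dusk, with spring 57.2%, winter 51.1%, noon 59.4% and dusk 62.9%, the highest of them below the first chemist's figure. The neighbouring dusk flask, charged with 2.1 mol% of free catalyst, scales the branch ratio to 0.921, a share of 47.9% at the charge. At its reading at 8.00 h, partner stands at 76.5% of its charge and free catalyst at 95.0%, so the ratio is 0.736 and the share 42.4%. That neighbouring flask reads 44.9%.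

Its constants are invented; the result is computed.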